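**Plan**

- Numbering: chain C1(OAc)–C2–C3–C4(C15H3) on C5; ring A C5=C10(C14H2O)–C9–C8–C7–C6(OAc); lactone C7–C11(=C13H2)–C12(=O)–O–C8.
- Enabling feature: the tetrasubstituted C5=C10 alkene of ring A bears at C5 the C4 branch, whose methyl C15 can be the =CH2 of a C4=C15/C5=C10 diene. Such a diene is the product of enyne metathesis between a C4≡C5 alkyne and a C10 methylidene.
- Cuts: the three ester C–O bonds and C11=C13; the C4–H bond (from C4=C15); C5=C10 together with C4=C15 (back to alkyne plus C10=CH2, the methylene carbon being C15); C5–C6 (acyl–alkyne coupling); C7–C8 (aldol) and the lactone C–O bond.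
- Forward: the trans γ-lactone is built first, the C1–C5 alkyne is joined at C6, ring A is closed onto the lactone by the metathesis, then C4 is set and C13 and the esters are added.
- Stereochemistry: C7 and C8 from an (S)-4-benzyloxazolidinone syn-aldol; C6 from an (S,S)-ruthenium transfer hydrogenation of the ynone; C4 from a hydrogenation anchored at the C14 hydroxyl and biased by the pseudoaxial C6 silyl ether.

Key step: step 10

Remark on the chemistry: the trans-fused lactone locks ring A with the C6 oxygen pseudoaxial (β face) and the diene is taken as twisted near perpendicular; a C6-hydroxyl anchor could then reach two rotamers leading to opposite C4 epimers, so the hydrogenation is anchored at the C14 hydroxyl with C6 carried as a bulky silyl ether.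

**Route**

Step 1
Reactants: 1 3-bromo-2-(bromomethyl)prop-1-ene; 2 4-methoxybenzyl alcohol
Product: 3 1-({[2-(bromomethyl)prop-2-en-1-yl]oxy}methyl)-4-methoxybenzene
Conditions: NaH (1.0 equiv), THF, 0 °C; then 1 (3 equiv), 0 °C to rt
Reagents that add atoms: none
Why: Williamson ether synthesis in which the sodium alkoxide of 2 displaces one primary allylic bromide of 1 (direct and allylic displacement give the same product), the excess of the symmetric dibromide keeping double substitution low.

Step 2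
Reactants: 3 1-({[2-(bromomethyl)prop-2-en-1-yl]oxy}methyl)-4-methoxybenzene
Product: 4 3-{[(4-methoxybenzyl)oxy]methyl}but-3-en-1-ol
Conditions: Zn dust, 37% aq. HCHO, THF/sat. aq. NH4Cl, 0 °C to rt
Reagents that add atoms: formaldehyde, C=O
Why: Aqueous Barbier allylation in which zinc inserts into the allylic C–Br bond and the allylzinc adds to formaldehyde through its γ-carbon, which for this symmetric 2-substituted allyl unit can give only the homoallylic alcohol with the 1,1-disubstituted alkene intact.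

Step 3
Reactants: 4 3-{[(4-methoxybenzyl)oxy]methyl}but-3-en-1-ol
Product: 5 3-{[(4-methoxybenzyl)oxy]methyl}but-3-enal
Conditions: Dess–Martin periodinane, pyridine, CH2Cl2, 0 °C to rt; crude aldehyde used at once
Reagents that add atoms: none
Why: Dess–Martin oxidation under pyridine buffering should give the β,γ-unsaturated aldehyde without acid or base strong enough to move the alkene into conjugation.

Step 4
Reactants: 6 (S)-4-benzyl-1,3-oxazolidin-2-one; 7 methyl 4-chloro-4-oxobutanoate
Product: 8 methyl 4-[(4S)-4-benzyl-2-oxo-1,3-oxazolidin-3-yl]-4-oxobutanoate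
Conditions: n-BuLi, THF, −78 °C; then 7, −78 to 0 °C
Reagents that add atoms: none
Why: N-Acylation of the lithiated oxazolidinone by the acid chloride is much faster than attack at the methyl ester and should give the succinate half-ester imide.

Step 5
Reactants: 8 methyl 4-[(4S)-4-benzyl-2-oxo-1,3-oxazolidin-3-yl]-4-oxobutanoate; 5 3-{[(4-methoxybenzyl)oxy]methyl}but-3-enal
Product: 10 trans-lactone imide (4S)-4-benzyl-3-{[(2R,3S)-2-(2-{[(4-methoxybenzyl)oxy]methyl}prop-2-en-1-yl)-5-oxotetrahydrofuran-3-yl]carbonyl}-1,3-oxazolidin-2-one, via aldol adduct 9 (not isolated)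
Conditions: 8, Bu2BOTf, i-Pr2NEt, CH2Cl2, −78 to 0 °C; 5, −78 to 0 °C; pH 7 buffer, MeOH, 30% H2O2, 0 °C; then PPTS (cat.), toluene, 50 °C
Reagents that add atoms: none
Why: Evans syn-aldol addition followed by lactonisation, in which the Z-boron enolate forms only on the imide side and reacts through a Zimmerman–Traxler chair with the (S)-benzyl auxiliary shielding one enolate face, so that C7 (S) and C8 (R) are set syn and attack of the C8 hydroxyl on the methyl ester closes the γ-lactone with the C6 and C9 arms trans.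

Step 6
Reactants: 10 trans-lactone imide
Product: 11 trans-lactone acid (2R,3S)-2-(2-{[(4-methoxybenzyl)oxy]methyl}prop-2-en-1-yl)-5-oxotetrahydrofuran-3-carboxylic acid
Conditions: LiOH, 30% H2O2, THF/H2O, 0 °C; Na2SO3 (aq.); 1 M HCl to pH 2–3
Reagents that add atoms: hydrogen peroxide, OO
Why: Hydroperoxide cleavage of the N-acyloxazolidinone, in which LiOOH attacks the exocyclic imide carbonyl selectively, sulfite reduces the peracid and any opened lactone recloses on acidification, so C7 and C8 are untouched.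

Step 7
Reactants: 12 pent-4-yn-1-ol
Product: 13 tert-butyl(dimethyl)(pent-4-yn-1-yloxy)silane
Conditions: TBSCl, imidazole, CH2Cl2, 0 °C to rt
Reagents that add atoms: tert-butyl(chloro)dimethylsilane, CC(C)(C)[Si](C)(C)Cl
Why: Standard imidazole-promoted silylation of a primary alcohol.

Step 8
Reactants: 11 trans-lactone acid; 13 tert-butyl(dimethyl)(pent-4-yn-1-yloxy)silane
Product: 15 ynone (4S,5R)-4-(6-{[tert-butyl(dimethyl)silyl]oxy}hex-2-ynoyl)-5-(2-{[(4-methoxybenzyl)oxy]methyl}prop-2-en-1-yl)dihydrofuran-2(3H)-one, via acid chloride 14 (not isolated)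
Conditions: 1-chloro-N,N,2-trimethylprop-1-en-1-amine, CH2Cl2, 0 °C to rt; then 13, PdCl2(PPh3)2 (2 mol %), CuI (copper monoiodide, 4 mol %), Et3N (1.1 equiv), THF, rt
Reagents that add atoms: none
Why: Acyl Sonogashira coupling, in which the neutral chloroenamine makes the acid chloride without free HCl (sparing the 4-methoxybenzyl ether) and oxidative addition of the C–Cl bond to zerovalent palladium followed by transfer of the copper acetylide gives the alkynyl ketone, while C7, the only epimerisable centre, already sits on the thermodynamically preferred trans side of the lactone.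

Step 9
Reactants: 15 ynone
Product: 16 trans-lactone enyne (4R,5R)-4-[(1S)-6-{[tert-butyl(dimethyl)silyl]oxy}-1-hydroxyhex-2-yn-1-yl]-5-(2-{[(4-methoxybenzyl)oxy]methyl}prop-2-en-1-yl)dihydrofuran-2(3H)-one
Conditions: Ru(p-cymene)[(S,S)-TsNCH(Ph)CH(Ph)NH] (2 mol %), i-PrOH, rt
Reagents that add atoms: none
Why: Noyori asymmetric transfer hydrogenation of an alkynyl ketone, in which the (S,S)-ruthenium amide–hydride passes hydride and proton through a six-membered transition state with the alkyne next to the arene ligand, giving the (S)-carbinol at C6 under catalyst control regardless of the adjacent C7 centre, while the base-free medium avoids β-elimination of the lactone oxygen.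

Step 10
Reactants: 16 trans-lactone enyne
Product: 17 bicyclic lactone diene (3aR,4S,7aR)-5-(5-{[tert-butyl(dimethyl)silyl]oxy}pent-1-en-2-yl)-4-hydroxy-6-{[(4-methoxybenzyl)oxy]methyl}-3a,4,7,7a-tetrahydro-1-benzofuran-2(3H)-one
Conditions: second-generation Grubbs catalyst RuCl2(=CHPh)(H2IMes)(PCy3) (10 mol % in two portions), toluene (0.005 M), 80 °C, argon
Reagents that add atoms: none
Why: Ring-closing enyne metathesis of a 1,7-enyne, closest in type to the known ruthenium-carbene closures of internal-alkyne enynes to 1-(alk-1-en-2-yl)cyclohexenes. The propagating Ru=CH2 adds across C4≡C5 with its carbon on the less hindered C4 (this carbon becomes C15), the ruthenacyclobutene opens to the vinylcarbene Ru=C5–C4=C15H2, and [2+2] cycloaddition and cycloreversion with the C10 methylidene form C5=C10 and return Ru=CH2. Ring A closes in the exo mode to a six-membered ring on the preformed trans-lactone. No stereocentre is created and C6 to C8 are not touched by the neutral conditions. The selectivity needed is exo closure over the seven-membered endo isomer and capture of the vinylcarbene by the hindered 1,1-disubstituted alkene over alkyne oligomerisation: the branched C6 carbinol directs ruthenium to C5 and ring size favours the six-membered ring, while high dilution and the absence of ethylene (which would divert the vinylcarbene to an acyclic 2,3-disubstituted butadiene) keep the intramolecular path ahead.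

Step 11
Reactants: 17 bicyclic lactone diene
Product: 18 C6 silyl ether (3aS,4S,7aR)-4-{[tert-butyl(dimethyl)silyl]oxy}-5-(5-{[tert-butyl(dimethyl)silyl]oxy}pent-1-en-2-yl)-6-{[(4-methoxybenzyl)oxy]methyl}-3a,4,7,7a-tetrahydro-1-benzofuran-2(3H)-one
Conditions: TBSOTf, 2,6-lutidine, CH2Cl2, −78 to 0 °C
Reagents that add atoms: tert-butyldimethylsilyl trifluoromethanesulfonate, CC(C)(C)[Si](C)(C)OS(=O)(=O)C(F)(F)F
Why: Silylation of the hindered pseudoaxial allylic C6 hydroxyl with the silyl triflate and a non-nucleophilic pyridine base, conditions under which the lactone and the 4-methoxybenzyl ether are inert.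

Step 12
Reactants: 18 C6 silyl ether
Product: 19 dienyl alcohol (3aS,4S,7aR)-4-{[tert-butyl(dimethyl)silyl]oxy}-5-(5-{[tert-butyl(dimethyl)silyl]oxy}pent-1-en-2-yl)-6-(hydroxymethyl)-3a,4,7,7a-tetrahydro-1-benzofuran-2(3H)-one
Conditions: DDQ, CH2Cl2/pH 7 phosphate buffer, 0 °C
Reagents that add atoms: none
Why: Oxidative cleavage of the 4-methoxybenzyl ether by DDQ through hydride abstraction at the electron-rich benzylic position and hydrolysis of the oxocarbenium ion should free the C14 hydroxyl while both silyl ethers and the twisted, hindered diene are left alone.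

Step 13
Reactants: 19 dienyl alcohol
Product: 20 saturated side-chain alcohol (3aS,4S,7aR)-4-{[tert-butyl(dimethyl)silyl]oxy}-5-[(2S)-5-{[tert-butyl(dimethyl)silyl]oxy}pentan-2-yl]-6-(hydroxymethyl)-3a,4,7,7a-tetrahydro-1-benzofuran-2(3H)-one
Conditions: H2 (50 bar), [Rh(nbd)(dppb)]BF4 (10 mol %), CH2Cl2, rt
Reagents that add atoms: none
Why: Hydroxyl-directed hydrogenation with a cationic rhodium diphosphine catalyst, in which the C14 hydroxyl anchors rhodium on the C10 flank of the twisted diene (six-membered chelate O14–C14–C10–C5–C4–Rh) and hydrogen reaches C4 of the 1,1-disubstituted alkene so that the new C4–H lies syn-coplanar with C14 (least A(1,3) strain) with the C3 chain on the α face away from the pseudoaxial β-C6 silyl ether and C15 on the β face, which is the 4S configuration, while the tetrasubstituted C5=C10 alkene is too hindered to be reduced.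

Step 14
Reactants: 20 saturated side-chain alcohol
Product: 23 α-methylene lactone (3aS,4S,7aR)-4-{[tert-butyl(dimethyl)silyl]oxy}-5-[(2S)-5-{[tert-butyl(dimethyl)silyl]oxy}pentan-2-yl]-6-(hydroxymethyl)-3-methylidene-3a,4,7,7a-tetrahydro-1-benzofuran-2(3H)-one, via Mannich base 21 (not isolated), via ammonium iodide 22 (not isolated)
Conditions: LiN(i-Pr)2 (2.5 equiv), THF, −78 °C; CH2=NMe2+ I−, −78 °C to rt; then MeI, MeOH, rt; then NaHCO3 (aq.), CH2Cl2, rt
Reagents that add atoms: dimethyl(methylidene)ammonium iodide, C=[N+](C)C.[I-]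
Why: Mannich-type α-methylenation of a lactone, in which the lithium enolate at C11 (formed beside the C14 alkoxide) is aminomethylated by the iminium salt and quaternisation followed by mild base-induced Hofmann-type elimination gives the exocyclic C11=C13 alkene without touching C7.

Step 15
Reactants: 23 α-methylene lactone
Product: 24 methacrylate [(3aS,4S,7aR)-4-{[tert-butyl(dimethyl)silyl]oxy}-5-[(2S)-5-{[tert-butyl(dimethyl)silyl]oxy}pentan-2-yl]-3-methylidene-2-oxo-2,3,3a,4,7,7a-hexahydro-1-benzofuran-6-yl]methyl 2-methylprop-2-enoate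
Conditions: methacrylic anhydride, Et3N, DMAP (cat.), CH2Cl2, 0 °C to rt
Reagents that add atoms: methacrylic anhydride, C=C(C)C(=O)OC(=O)C(C)=C
Why: DMAP-catalysed acylation of the primary allylic C14 hydroxyl, the only free hydroxyl in the molecule, by the anhydride.

Step 16
Reactants: 24 methacrylate
Product: 25 diol [(3aR,4S,7aR)-4-hydroxy-5-[(2S)-5-hydroxypentan-2-yl]-3-methylidene-2-oxo-2,3,3a,4,7,7a-hexahydro-1-benzofuran-6-yl]methyl 2-methylprop-2-enoate
Conditions: HF·pyridine, pyridine, THF, 0 °C to rt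
Reagents that add atoms: none
Why: Fluoride-mediated cleavage of both silyl ethers under buffered acidic conditions, which avoid alkoxide formation and hence oxa-Michael addition to the α-methylene lactone or acyl migration.

Step 17
Reactants: 25 diol
Product: 26 target [(3aS,4S,7aR)-4-acetoxy-5-[(2S)-5-acetoxypentan-2-yl]-3-methylidene-2-oxo-2,3,3a,4,7,7a-hexahydro-1-benzofuran-6-yl]methyl 2-methylprop-2-enoate
Conditions: Ac2O, pyridine, DMAP (cat.), CH2Cl2, 0 °C to rt
Reagents that add atoms: acetic anhydride, CC(=O)OC(C)=O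
Why: DMAP-catalysed acetylation of the primary C1 and the secondary allylic C6 hydroxyls should give the diacetate without affecting the conjugated esters.

**Compound list**

1 | 3-bromo-2-(bromomethyl)prop-1-ene | C=C(CBr)CBr | starting material
2 | 4-methoxybenzyl alcohol | COc1ccc(CO)cc1 | starting material
3 | 1-({[2-(bromomethyl)prop-2-en-1-yl]oxy}methyl)-4-methoxybenzene | C=C(CBr)COCc1ccc(OC)cc1 | intermediate
4 | 3-{[(4-methoxybenzyl)oxy]methyl}but-3-en-1-ol | C=C(CCO)COCc1ccc(OC)cc1 | intermediate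
5 | 3-{[(4-methoxybenzyl)oxy]methyl}but-3-enal | C=C(CC=O)COCc1ccc(OC)cc1 | intermediate
6 | (S)-4-benzyl-1,3-oxazolidin-2-one | O=C1N[C@@H](Cc2ccccc2)CO1 | starting material
7 | methyl 4-chloro-4-oxobutanoate | COC(=O)CCC(Cl)=O | starting material
8 | methyl 4-[(4S)-4-benzyl-2-oxo-1,3-oxazolidin-3-yl]-4-oxobutanoate | COC(=O)CCC(=O)N1[C@@H](Cc2ccccc2)COC1=O | intermediate
9 | aldol adduct, methyl (3S,4R)-3-{[(4S)-4-benzyl-2-oxo-1,3-oxazolidin-3-yl]carbonyl}-4-hydroxy-6-{[(4-methoxybenzyl)oxy]methyl}hept-6-enoate | COC(=O)C[C@H](C(=O)N1[C@@H](Cc2ccccc2)COC1=O)[C@H](O)CC(=C)COCc1ccc(OC)cc1 | intermediate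
10 | trans-lactone imide, (4S)-4-benzyl-3-{[(2R,3S)-2-(2-{[(4-methoxybenzyl)oxy]methyl}prop-2-en-1-yl)-5-oxotetrahydrofuran-3-yl]carbonyl}-1,3-oxazolidin-2-one | O=C1C[C@H](C(=O)N2[C@@H](Cc3ccccc3)COC2=O)[C@@H](CC(=C)COCc2ccc(OC)cc2)O1 | intermediate
11 | trans-lactone acid, (2R,3S)-2-(2-{[(4-methoxybenzyl)oxy]methyl}prop-2-en-1-yl)-5-oxotetrahydrofuran-3-carboxylic acid | O=C1C[C@H](C(=O)O)[C@@H](CC(=C)COCc2ccc(OC)cc2)O1 | intermediate
12 | pent-4-yn-1-ol | C#CCCCO | starting material
13 | tert-butyl(dimethyl)(pent-4-yn-1-yloxy)silane | C#CCCCO[Si](C)(C)C(C)(C)C | intermediate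
14 | acid chloride, (2R,3S)-2-(2-{[(4-methoxybenzyl)oxy]methyl}prop-2-en-1-yl)-5-oxotetrahydrofuran-3-carbonyl chloride | O=C1C[C@H](C(=O)Cl)[C@@H](CC(=C)COCc2ccc(OC)cc2)O1 | intermediate
15 | ynone, (4S,5R)-4-(6-{[tert-butyl(dimethyl)silyl]oxy}hex-2-ynoyl)-5-(2-{[(4-methoxybenzyl)oxy]methyl}prop-2-en-1-yl)dihydrofuran-2(3H)-one | O=C1C[C@H](C(=O)C#CCCCO[Si](C)(C)C(C)(C)C)[C@@H](CC(=C)COCc2ccc(OC)cc2)O1 | intermediate
16 | trans-lactone enyne, (4R,5R)-4-[(1S)-6-{[tert-butyl(dimethyl)silyl]oxy}-1-hydroxyhex-2-yn-1-yl]-5-(2-{[(4-methoxybenzyl)oxy]methyl}prop-2-en-1-yl)dihydrofuran-2(3H)-one | O=C1C[C@H]([C@H](O)C#CCCCO[Si](C)(C)C(C)(C)C)[C@@H](CC(=C)COCc2ccc(OC)cc2)O1 | intermediate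
17 | bicyclic lactone diene, (3aR,4S,7aR)-5-(5-{[tert-butyl(dimethyl)silyl]oxy}pent-1-en-2-yl)-4-hydroxy-6-{[(4-methoxybenzyl)oxy]methyl}-3a,4,7,7a-tetrahydro-1-benzofuran-2(3H)-one | COc1ccc(COCC2=C(C(=C)CCCO[Si](C)(C)C(C)(C)C)[C@@H](O)[C@H]3CC(=O)O[C@@H]3C2)cc1 | intermediate
18 | C6 silyl ether, (3aS,4S,7aR)-4-{[tert-butyl(dimethyl)silyl]oxy}-5-(5-{[tert-butyl(dimethyl)silyl]oxy}pent-1-en-2-yl)-6-{[(4-methoxybenzyl)oxy]methyl}-3a,4,7,7a-tetrahydro-1-benzofuran-2(3H)-one | COc1ccc(COCC2=C(C(=C)CCCO[Si](C)(C)C(C)(C)C)[C@@H](O[Si](C)(C)C(C)(C)C)[C@H]3CC(=O)O[C@@H]3C2)cc1 | intermediate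
19 | dienyl alcohol, (3aS,4S,7aR)-4-{[tert-butyl(dimethyl)silyl]oxy}-5-(5-{[tert-butyl(dimethyl)silyl]oxy}pent-1-en-2-yl)-6-(hydroxymethyl)-3a,4,7,7a-tetrahydro-1-benzofuran-2(3H)-one | OCC1=C(C(=C)CCCO[Si](C)(C)C(C)(C)C)[C@@H](O[Si](C)(C)C(C)(C)C)[C@H]2CC(=O)O[C@@H]2C1 | intermediate
20 | saturated side-chain alcohol, (3aS,4S,7aR)-4-{[tert-butyl(dimethyl)silyl]oxy}-5-[(2S)-5-{[tert-butyl(dimethyl)silyl]oxy}pentan-2-yl]-6-(hydroxymethyl)-3a,4,7,7a-tetrahydro-1-benzofuran-2(3H)-one | OCC1=C([C@@H](C)CCCO[Si](C)(C)C(C)(C)C)[C@@H](O[Si](C)(C)C(C)(C)C)[C@H]2CC(=O)O[C@@H]2C1 | intermediate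
21 | Mannich base, 3-[(dimethylamino)methyl] derivative of 20 (mixture at C11) | OCC1=C([C@@H](C)CCCO[Si](C)(C)C(C)(C)C)[C@@H](O[Si](C)(C)C(C)(C)C)[C@H]2C(CN(C)C)C(=O)O[C@@H]2C1 | intermediate
22 | ammonium iodide, 3-[(trimethylammonio)methyl] derivative of 20, iodide salt (mixture at C11) | OCC1=C([C@@H](C)CCCO[Si](C)(C)C(C)(C)C)[C@@H](O[Si](C)(C)C(C)(C)C)[C@H]2C(C[N+](C)(C)C)C(=O)O[C@@H]2C1.[I-] | intermediate
23 | α-methylene lactone, (3aS,4S,7aR)-4-{[tert-butyl(dimethyl)silyl]oxy}-5-[(2S)-5-{[tert-butyl(dimethyl)silyl]oxy}pentan-2-yl]-6-(hydroxymethyl)-3-methylidene-3a,4,7,7a-tetrahydro-1-benzofuran-2(3H)-one | OCC1=C([C@@H](C)CCCO[Si](C)(C)C(C)(C)C)[C@@H](O[Si](C)(C)C(C)(C)C)[C@H]2C(=C)C(=O)O[C@@H]2C1 | intermediate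
24 | methacrylate, [(3aS,4S,7aR)-4-{[tert-butyl(dimethyl)silyl]oxy}-5-[(2S)-5-{[tert-butyl(dimethyl)silyl]oxy}pentan-2-yl]-3-methylidene-2-oxo-2,3,3a,4,7,7a-hexahydro-1-benzofuran-6-yl]methyl 2-methylprop-2-enoate | C=C(C)C(=O)OCC1=C([C@@H](C)CCCO[Si](C)(C)C(C)(C)C)[C@@H](O[Si](C)(C)C(C)(C)C)[C@H]2C(=C)C(=O)O[C@@H]2C1 | intermediate
25 | diol, [(3aR,4S,7aR)-4-hydroxy-5-[(2S)-5-hydroxypentan-2-yl]-3-methylidene-2-oxo-2,3,3a,4,7,7a-hexahydro-1-benzofuran-6-yl]methyl 2-methylprop-2-enoate | C=C(C)C(=O)OCC1=C([C@@H](C)CCCO)[C@@H](O)[C@H]2C(=C)C(=O)O[C@@H]2C1 | intermediate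
26 | CNP0157277.1, [(3aS,4S,7aR)-4-acetoxy-5-[(2S)-5-acetoxypentan-2-yl]-3-methylidene-2-oxo-2,3,3a,4,7,7a-hexahydro-1-benzofuran-6-yl]methyl 2-methylprop-2-enoate | C=C(C)C(=O)OCC1=C([C@@H](C)CCCOC(C)=O)[C@@H](OC(C)=O)[C@H]2C(=C)C(=O)O[C@@H]2C1 | target

**Step count**

Total: 17 steps. Longest linear sequence: 15 steps (steps 1–3, 5, 6, 8–17).

**Steps most likely to fail**

Step 10. The ruthenium vinylcarbene may fail to engage the hindered C10 methylidene, so that the catalyst decays and the alkyne oligomerises, or closure may drift to the endo sense. The fallback replaces carbene metathesis by π-acid catalysis and sets out from 16. The C6 hydroxyl would first be silylated (TBSOTf, 2,6-lutidine) to the bis-silyl enyne (4S,5R)-4-[(1S)-1,6-bis{[tert-butyl(dimethyl)silyl]oxy}hex-2-yn-1-yl]-5-(2-{[(4-methoxybenzyl)oxy]methyl}prop-2-en-1-yl)dihydrofuran-2(3H)-one F1. Heating F1 with PtCl2 (cat.) in toluene at 80 °C should then bring about the known platinum-catalysed skeletal rearrangement of 1,7-enynes to 1-vinylcyclohexenes. In that process the 1,1-disubstituted alkene attacks the platinum-bound alkyne in the exo sense and its methylene carbon migrates to C4, and the tertiary cation character at C10 helps instead of hindering. The product is 18, where the fallback rejoins the route.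

Step 13. Hydrogen may be delivered to the wrong face of C4=C15 if the rotamer with the C3 chain on the β face reacts, and 1,4-reduction of the diene may compete.

Step 8. The amine base may trigger ketene formation from the acid chloride or β-elimination of the lactone carboxylate from the newly formed ynone. The fallback avoids having a free enolisable ketone under basic conditions and sets out from 11. Coupling with N,O-dimethylhydroxylamine hydrochloride (EDC·HCl, N-methylmorpholine, CH2Cl2) would give the Weinreb amide (2R,3S)-N-methoxy-N-methyl-2-(2-{[(4-methoxybenzyl)oxy]methyl}prop-2-en-1-yl)-5-oxotetrahydrofuran-3-carboxamide F2. Addition of the lithium acetylide of 13 (n-BuLi, THF, −78 °C) should stop at the chelated tetrahedral adduct, which releases the ketone only on aqueous work-up. This rejoins the route at 15.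

**Further compounds**

F1 | step 10 | (4S,5R)-4-[(1S)-1,6-bis{[tert-butyl(dimethyl)silyl]oxy}hex-2-yn-1-yl]-5-(2-{[(4-methoxybenzyl)oxy]methyl}prop-2-en-1-yl)dihydrofuran-2(3H)-one | O=C1C[C@H]([C@H](O[Si](C)(C)C(C)(C)C)C#CCCCO[Si](C)(C)C(C)(C)C)[C@@H](CC(=C)COCc2ccc(OC)cc2)O1
F2 | step 8 | (2R,3S)-N-methoxy-N-methyl-2-(2-{[(4-methoxybenzyl)oxy]methyl}prop-2-en-1-yl)-5-oxotetrahydrofuran-3-carboxamide | O=C1C[C@H](C(=O)N(C)OC)[C@@H](CC(=C)COCc2ccc(OC)cc2)O1
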